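Naphthalene locants follow the target throughout: C1 (carbonyl on C8a), C2–OH, C3–H, C4 (carbonyl on C4a), C5–OH, C6 aroyl, C7 CH2–pyranone, C8–H. Ring A is the orsellinyl ring (primed locants), rings B and C the naphthoquinone, ring D the pyranone.

## The problem

Target 27 joins an orsellinyl ring (ring A), a 2,5-dihydroxy-1,4-naphthoquinone (rings B and C) and a 4-hydroxy-2-pyranone (ring D). Ring A hangs on C6 through a ketone and ring D on C7 through a methylene. Ring B carries a substituent on five of its six carbons (C4a, C5, C6, C7, C8a), with hydrogen only at C8, so it has to be assembled with everything in place. The molecule has no stereocentre. The selectivity questions are regiochemical: the ring C oxygen must sit on C2 and not on C3, and ring B needs oxygen at C5 only. The diaryl ketone has four ortho substituents, which shields it from nucleophiles but rules out forming it late. The hydroxyquinone will not tolerate dienes, strong nucleophiles, base or reductants, and the hydroxypyranone is a base- and hydrogenation-sensitive lactone. A carbonyl in the C7 side chain stands in a 1,5-relation to the diaryl ketone and can cyclize onto it under acid. The enabling feature is that the C5 oxygen lies next to C4a while C8 is unsubstituted. A C4a–C8a aryne is therefore polarized by one inductive substituent and open at its distal end, and the four carbons C1–C4 with the C2 oxygen can be delivered as a furan.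

## Retrosynthesis

**27 to 26.** The hydroxyls at C2, C5, C2' and C4' are traced to methyl ethers, cutting four O–CH3 bonds. Methyl is preferred to benzyl or silyl because ring A is available as its dimethyl ether (aldehyde 3) and because the C2 methoxy group is needed to steer two earlier steps. The forward step must cleave the unchelated C4' ether without harming rings C and D.

**26 to 25 to 24.** The C4 carbonyl oxygen is removed: quinone 26 comes from 2-methoxy-1-naphthol 25 by para-oxidation, the C2 methoxy group closing the ortho pathway. The quinone is placed second to last because it would not survive diene 8 or the base used to close ring D. Naphthol 25 is released from benzyl ether 24.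

**24 to 23 to 22 to 21 + 8.** Ring D is opened at the lactone C–O bond to diketo ester 23, taken back to hydroxy keto ester 22, and cut at the C–C bond between the carbinol carbon and the terminal carbon of diene 8. The alternative acylation of an arylacetic acid derivative is set aside: that acid, with its ortho aroyl group, would close to a lactol or enol lactone, and its activated forms enolize. Aldehyde 21 reacts under Lewis acid conditions, and diene 8 is already in the route.

**21 to 20 to 19 to 17.** Aldehyde 21 comes from alcohol 20, the benzyl ether of diol 19. Diol 19 is the acid-isomerized and desilylated form of cycloadduct 17, reached through naphthol 18. The forward step must break the C4–O bond of the bridge rather than C1–O, which the C2 methoxy group ensures.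

**17 to 13 + 14.** The key cut severs C1–C8a and C4–C4a, giving aryne 16 (from iodo triflate 13 through arylmagnesium 15) and 3-methoxyfuran 14. A Friedel–Crafts annulation, or a quinone Diels–Alder reaction onto a preformed ring C, would have no simple handle on C2 versus C3. Here the existing C5 oxygen decides the orientation. The precursor drops from a naphthalene to a benzene plus a commercial furan.

**13 to 12 to 11 to 10.** The O–CH3, O–S and C–I bonds are cut in turn, leading to resorcinol 10. The forward steps rely on intrinsic differences: the position between the hydroxyls is the most activated, the C8a hydroxyl is free and the C5 hydroxyl is chelated to the ketone.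

**10 to 5 + 8.** Ring B is cut at C5–C6 and C7–C8 into ynone 5 and diene 8. Friedel–Crafts acylation of a resorcinol by a ring A acid would have to form the tetra-ortho-substituted ketone directly. The cycloaddition makes it from an unhindered ynone and fixes the 1,3-dioxygenation at once.

**5 to 4 to 2 + 3; 2 from 1; 8 from 7 from 6.** Ynone 5 is the oxidized adduct 4 of alkyne 2 and aldehyde 3. Alkyne 2 is the silyl ether of 1, and diene 8 comes from methyl acetoacetate 6 through enol ether 7. Ester 6 thus supplies carbons to both ring B and ring D.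

## Roads not taken

**Alternative 1:** Ring A is cut at C1'–C6'. In the forward step aqueous base opens 4-pyranone A1 to tetraketone A2, whose C1' methylene condenses with the terminal methyl ketone to give orsellinyl ketone A3.
- Merits: the ring A substitution pattern follows from the chain, and both ring A hydroxyls arrive free. The stubborn C4' ether cleavage of the chosen route is avoided, which is a real advantage.
- Weak points: A1 presupposes the complete tetramethoxynaphthalene with its crowded C6 acyl group, so the ring C regiochemistry and the substitution of ring B remain unsolved. The 1,3-diketone next to the hindered naphthyl carbonyl in A2 is open to retro-Claisen cleavage. The free resorcinol of A3 would not survive the later oxidative release of the quinone and would need protection again.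
- Comparison: the chosen plan takes ring A from a commercial aldehyde and spends its key step on the naphthalene problem this road leaves open.

**Alternative 2:** Ring B is cut at C6–C7. In the forward step the central carbon of the 1,3-diketone in A4 condenses with the side-chain ketone to give naphthol A5.
- Merits: this is the most convergent road, and ring D is in place before ring B closes. No side-chain steps follow, whereas the chosen plan spends five steps on the side chain after its key step.
- Weak points: A4 has five carbonyl groups and several acidic methylenes. The benzylic methylene can close onto the ring A ketone in a competing six-membered aldol mode. The methoxypyranone is base-sensitive. A4 itself needs a pentasubstituted benzene with two adjacent carbonyl chains.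
- Comparison: it is shorter after ring closure, but nothing in the structure biases the selectivity. The chosen plan has an inductive effect of known direction to rely on.

**Alternative 3:** Ring A is cut at C1'–C2' and C5'–C6'. Naphthyl ynone A6 and diene 8 combine by [4+2] cycloaddition with loss of methanol to give A7.
- Merits: this is the same reaction type as step 6 of the chosen route, so it is equally reliable, and it also delivers ring A unprotected.
- Weak points: A6 again requires the finished naphthalene and a hindered acyl group at C6. The free resorcinol of A7 must then pass through side-chain oxidation and oxidative quinone release.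
- Comparison: it is equal in reliability and better in the final deprotection. The chosen plan uses the same cycloaddition earlier, where it builds the more substituted ring B and installs the C5 oxygen that steers the aryne.

Key step: step 10

Remark: the target is achiral and is treated in the tautomeric form drawn (2-hydroxy-1,4-naphthoquinone, 4-hydroxy-2-pyranone); the stereocentres of 4, 9, 17 and 22 are racemic and are all removed later.

## Route

Step 1
Reactants: 1 but-3-yn-1-ol
Product: 2 tert-butyl(but-3-yn-1-yloxy)dimethylsilane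
Conditions: TBSCl, imidazole, DMF, rt
Reagents that add atoms: tert-butyldimethylsilyl chloride, CC(C)(C)[Si](C)(C)Cl
Why: Standard imidazole-promoted silylation of a primary alcohol; the silyl ether masks the future ring D carbon through the organometallic steps.

Step 2
Reactants: 2 tert-butyl(but-3-yn-1-yloxy)dimethylsilane; 3 2,4-dimethoxy-6-methylbenzaldehyde
Product: 4 racemic 5-{[tert-butyl(dimethyl)silyl]oxy}-1-(2,4-dimethoxy-6-methylphenyl)pent-2-yn-1-ol
Conditions: n-BuLi, THF, −78 °C; then 3, −78 °C to 0 °C; aq. NH4Cl
Reagents that add atoms: none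
Why: Addition of a lithium acetylide to a non-enolizable aldehyde; the carbinol centre is formed racemic and is removed in step 3.

Step 3
Reactants: 4 racemic propargylic alcohol
Product: 5 5-{[tert-butyl(dimethyl)silyl]oxy}-1-(2,4-dimethoxy-6-methylphenyl)pent-2-yn-1-one
Conditions: MnO2, CH2Cl2, rt
Reagents that add atoms: none
Why: MnO2 oxidizes the doubly activated (benzylic and propargylic) alcohol selectively and leaves the silyl ether alone.

Step 4
Reactants: 6 methyl acetoacetate
Product: 7 methyl 3-(trimethylsilyloxy)but-2-enoate (E/Z mixture, both isomers serve)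
Conditions: TMSCl, Et3N, hexane, rt
Reagents that add atoms: chlorotrimethylsilane, C[Si](C)(C)Cl
Why: O-silylation of the enol of a β-keto ester, the usual first stage in preparing a 1,3-bis(silyloxy)diene.

Step 5
Reactants: 7 methyl 3-(trimethylsilyloxy)but-2-enoate
Product: 8 1-methoxy-1,3-bis(trimethylsilyloxy)buta-1,3-diene
Conditions: LiN(i-Pr)2, THF, −78 °C; then TMSCl, −78 °C to rt
Reagents that add atoms: chlorotrimethylsilane, C[Si](C)(C)Cl
Why: γ-Deprotonation of the vinylogous ester and O-silylation of the dienolate give the bis-silyl dienol ether, a standard preparation; the diene is used without chromatography.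

Step 6
Reactants: 5 ynone; 8 1-methoxy-1,3-bis(trimethylsilyloxy)buta-1,3-diene
Product: 10 [2-(2-{[tert-butyl(dimethyl)silyl]oxy}ethyl)-4,6-dihydroxyphenyl](2,4-dimethoxy-6-methylphenyl)methanone, via cyclohexadiene cycloadduct 9 (not isolated)
Conditions: PhMe, 90 °C; then aq. citric acid, THF, rt
Reagents that add atoms: none
Why: Diels–Alder benzannulation of an ynone with a 1-alkoxy-1,3-bis(silyloxy)diene: the CH2 terminus adds to the β-carbon of the ynone and the ketene acetal carbon to the α-carbon. Mild acid then removes methanol and the trimethylsilyl groups from 9 to give the resorcinol with the acyl group between a hydroxyl and the side chain; the primary silyl ether survives citric acid.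

Step 7
Reactants: 10 resorcinol ketone
Product: 11 [6-(2-{[tert-butyl(dimethyl)silyl]oxy}ethyl)-2,4-dihydroxy-3-iodophenyl](2,4-dimethoxy-6-methylphenyl)methanone
Conditions: I2, NaHCO3, THF/H2O, 0 °C
Reagents that add atoms: iodine, II
Why: Electrophilic iodination of a resorcinol in aqueous hydrogencarbonate goes to the carbon between the two hydroxyls, as known for resorcinol and 2,4-dihydroxyaryl ketones; the other free position is flanked by the side chain.

Step 8
Reactants: 11 iodoresorcinol ketone
Product: 12 5-(2-{[tert-butyl(dimethyl)silyl]oxy}ethyl)-4-(2,4-dimethoxy-6-methylbenzoyl)-3-hydroxy-2-iodophenyl trifluoromethanesulfonate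
Conditions: PhNTf2 (1.05 equiv), Et3N, CH2Cl2, 0 °C to rt
Reagents that add atoms: N-phenylbis(trifluoromethanesulfonimide), O=S(=O)(N(c1ccccc1)S(=O)(=O)C(F)(F)F)C(F)(F)F
Why: Selective O-sulfonylation: the hydroxyl para to the ketone is the more acidic and is free, whereas the ortho hydroxyl is hydrogen-bonded to the carbonyl, so one equivalent of the mild triflating agent reacts at the para oxygen, as known for 2,4-dihydroxyaryl ketones.

Step 9
Reactants: 12 hydroxy iodo triflate
Product: 13 5-(2-{[tert-butyl(dimethyl)silyl]oxy}ethyl)-4-(2,4-dimethoxy-6-methylbenzoyl)-2-iodo-3-methoxyphenyl trifluoromethanesulfonate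
Conditions: MeI, K2CO3, acetone, 50 °C
Reagents that add atoms: iodomethane, CI
Why: Williamson methylation of the remaining chelated phenol; the aryl triflate and the silyl ether are stable to carbonate and iodomethane.

Step 10
Reactants: 13 iodo triflate; 14 3-methoxyfuran
Product: 17 racemic (1R*,4R*)-[7-(2-{[tert-butyl(dimethyl)silyl]oxy}ethyl)-2,5-dimethoxy-1,4-dihydro-1,4-epoxynaphthalen-6-yl](2,4-dimethoxy-6-methylphenyl)methanone, via arylmagnesium chloride 15 (not isolated), via aryne 16 (not isolated)
Conditions: 14 (5 equiv), i-PrMgCl·LiCl (1.1 equiv), THF, −78 °C to 0 °C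
Reagents that add atoms: none
Why: Iodine–magnesium exchange at C4a is far faster than attack on the tetra-ortho-substituted ketone, and arylmagnesium 15 expels the neighbouring triflate to give aryne 16. The aryne is trapped by the furan in a concerted but asynchronous [4+2] cycloaddition, the known Diels–Alder reaction of furans with 3-alkoxyarynes generated from ortho-iodoaryl triflates. Ring C closes by intermolecular [4+2] annulation onto the C4a–C8a edge of ring B, forming C1–C8a and C4–C4a together and giving the oxygen-bridged cyclohexadiene. The two bridgehead stereocentres C1 and C4 arise in the same event; suprafacial addition and the one-atom bridge fix their relative configuration, and no absolute control is needed because step 11 erases both. The selectivity required is regiochemical. Inductive withdrawal by the C5 methoxy group makes the distal carbon C8a the electrophilic terminus of 16, and the largest HOMO coefficient of the furan lies at C2, beside the methoxy-bearing carbon. Their union puts the methoxy group on C2 of the new ring, and the unsubstituted C8 leaves that terminus unhindered. Excess furan and low temperature keep the Grignard reagent from adding to the aryne.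

Step 11
Reactants: 17 racemic cycloadduct
Product: 19 6-(2,4-dimethoxy-6-methylbenzoyl)-7-(2-hydroxyethyl)-2,5-dimethoxynaphthalen-1-ol, via naphthol silyl ether 18 (not isolated)
Conditions: CSA (0.2 equiv), CH2Cl2, 0 °C to rt; then MeOH, rt; under argon
Reagents that add atoms: none
Why: Acid isomerization of a 1,4-epoxy-1,4-dihydronaphthalene: the C4–O bond ionizes because the cation is a vinylogous oxocarbenium ion stabilized by the C2 methoxy group, and loss of the C1 proton aromatizes ring C to the 2-methoxy-1-naphthol 18, removing both stereocentres. Added methanol then cleaves the primary silyl ether under the same acid.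

Step 12
Reactants: 19 naphthol diol
Product: 20 [1-(benzyloxy)-7-(2-hydroxyethyl)-2,5-dimethoxynaphthalen-6-yl](2,4-dimethoxy-6-methylphenyl)methanone
Conditions: BnBr (1.1 equiv), K2CO3, acetone, 50 °C, under argon
Reagents that add atoms: benzyl bromide, BrCc1ccccc1
Why: Phenol-selective Williamson etherification, since carbonate deprotonates only the naphthol; the benzyl group shields the oxidation-prone naphthol through steps 13 to 16.

Step 13
Reactants: 20 benzyl ether alcohol
Product: 21 2-[1-(benzyloxy)-6-(2,4-dimethoxy-6-methylbenzoyl)-2,5-dimethoxynaphthalen-7-yl]acetaldehyde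
Conditions: DMP, NaHCO3, CH2Cl2, 0 °C to rt
Reagents that add atoms: none
Why: Buffered periodinane oxidation of a primary alcohol stops at the aldehyde and tolerates aryl ethers; the arylacetaldehyde is used at once.

Step 14
Reactants: 21 arylacetaldehyde; 8 1-methoxy-1,3-bis(trimethylsilyloxy)buta-1,3-diene
Product: 22 racemic methyl 6-[1-(benzyloxy)-6-(2,4-dimethoxy-6-methylbenzoyl)-2,5-dimethoxynaphthalen-7-yl]-5-hydroxy-3-oxohexanoate
Conditions: 8 (1.5 equiv), BF3·OEt2, CH2Cl2, −78 °C; aq. NH4Cl
Reagents that add atoms: none
Why: Vinylogous Mukaiyama aldol addition of the diene terminus to the Lewis-acid-activated aldehyde; the non-basic conditions avoid enolization of the arylacetaldehyde and the hindered diaryl ketone does not compete. The new carbinol centre is racemic and is oxidized away in step 15.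

Step 15
Reactants: 22 racemic hydroxy keto ester
Product: 23 methyl 6-[1-(benzyloxy)-6-(2,4-dimethoxy-6-methylbenzoyl)-2,5-dimethoxynaphthalen-7-yl]-3,5-dioxohexanoate
Conditions: DMP (1.2 equiv), CH2Cl2, 0 °C to rt
Reagents that add atoms: none
Why: Periodinane oxidation of a β-hydroxy ketone to the 1,3-diketone, the usual second stage of the aldol, oxidation and lactonization route to 6-substituted 4-hydroxy-2-pyranones; limiting the oxidant prevents oxidation of the active methylene.

Step 16
Reactants: 23 diketo ester
Product: 24 6-{[1-(benzyloxy)-6-(2,4-dimethoxy-6-methylbenzoyl)-2,5-dimethoxynaphthalen-7-yl]methyl}-4-hydroxy-2H-pyran-2-one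
Conditions: DBU, PhMe, rt to 60 °C; then 1 M HCl
Reagents that add atoms: none
Why: Base-promoted lactonization of a 3,5-dioxo ester: the C5 enolate oxygen is acylated by the methyl ester with loss of methanol, closing ring D. The tetra-ortho-substituted diaryl ketone is too shielded to intercept the enolate.

Step 17
Reactants: 24 benzyl-protected pyranone
Product: 25 6-{[6-(2,4-dimethoxy-6-methylbenzoyl)-1-hydroxy-2,5-dimethoxynaphthalen-7-yl]methyl}-4-hydroxy-2H-pyran-2-one
Conditions: H2 (1 atm), Pd/C, EtOAc, rt
Reagents that add atoms: none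
Why: Hydrogenolysis of an aryl benzyl ether is much faster than reduction of the pyranone or of the hindered ketone at one atmosphere; the naphthol is taken on without storage.

Step 18
Reactants: 25 naphthol pyranone
Product: 26 6-(2,4-dimethoxy-6-methylbenzoyl)-7-[(4-hydroxy-2-oxo-2H-pyran-6-yl)methyl]-2,5-dimethoxynaphthalene-1,4-dione
Conditions: (KSO3)2NO, KH2PO4, acetone/H2O, 0 °C to rt
Reagents that add atoms: potassium nitrosodisulfonate, [K+].[K+].[O]N(S(=O)(=O)[O-])S(=O)(=O)[O-]
Why: Teuber oxidation: a 1-naphthol with a free para position is converted to the 1,4-quinone by two equivalents of the nitroxyl radical; the methoxy group at C2 closes the ortho-quinone pathway.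

Step 19
Reactants: 26 tetramethyl ether quinone
Product: 27 6-(2,4-dihydroxy-6-methylbenzoyl)-2,5-dihydroxy-7-[(4-hydroxy-2-oxo-2H-pyran-6-yl)methyl]naphthalene-1,4-dione (CNP0158797.0)
Conditions: BBr3 (excess), CH2Cl2, −78 °C to rt; then H2O
Reagents that add atoms: none
Why: Lewis acid ether cleavage: the quinone vinylogous ester and the two carbonyl-chelated ethers (C5, C2') cleave readily and the C4' ether at room temperature; hydrolysis of the boron esters releases 27.

## Compound list

1 | but-3-yn-1-ol | C#CCCO | starting material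
2 | tert-butyl(but-3-yn-1-yloxy)dimethylsilane | C#CCCO[Si](C)(C)C(C)(C)C | intermediate
3 | 2,4-dimethoxy-6-methylbenzaldehyde | COc1cc(C)c(C=O)c(OC)c1 | starting material
4 | racemic 5-{[tert-butyl(dimethyl)silyl]oxy}-1-(2,4-dimethoxy-6-methylphenyl)pent-2-yn-1-ol | COc1cc(C)c(C(O)C#CCCO[Si](C)(C)C(C)(C)C)c(OC)c1 | intermediate
5 | 5-{[tert-butyl(dimethyl)silyl]oxy}-1-(2,4-dimethoxy-6-methylphenyl)pent-2-yn-1-one | COc1cc(C)c(C(=O)C#CCCO[Si](C)(C)C(C)(C)C)c(OC)c1 | intermediate
6 | methyl acetoacetate | COC(=O)CC(C)=O | starting material
7 | methyl 3-(trimethylsilyloxy)but-2-enoate (E/Z mixture) | COC(=O)C=C(C)O[Si](C)(C)C | intermediate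
8 | 1-methoxy-1,3-bis(trimethylsilyloxy)buta-1,3-diene | COC(O[Si](C)(C)C)=CC(=C)O[Si](C)(C)C | intermediate
9 | racemic cyclohexa-1,4-diene cycloadduct of 5 and 8 (6-methoxy-4,6-bis(trimethylsilyloxy) ring carrying the aroyl group at C1 and the silyloxyethyl group at C2), not isolated | COC1(O[Si](C)(C)C)C=C(O[Si](C)(C)C)CC(CCO[Si](C)(C)C(C)(C)C)=C1C(=O)c1c(C)cc(OC)cc1OC | intermediate
10 | [2-(2-{[tert-butyl(dimethyl)silyl]oxy}ethyl)-4,6-dihydroxyphenyl](2,4-dimethoxy-6-methylphenyl)methanone | COc1cc(C)c(C(=O)c2c(O)cc(O)cc2CCO[Si](C)(C)C(C)(C)C)c(OC)c1 | intermediate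
11 | [6-(2-{[tert-butyl(dimethyl)silyl]oxy}ethyl)-2,4-dihydroxy-3-iodophenyl](2,4-dimethoxy-6-methylphenyl)methanone | COc1cc(C)c(C(=O)c2c(O)c(I)c(O)cc2CCO[Si](C)(C)C(C)(C)C)c(OC)c1 | intermediate
12 | 5-(2-{[tert-butyl(dimethyl)silyl]oxy}ethyl)-4-(2,4-dimethoxy-6-methylbenzoyl)-3-hydroxy-2-iodophenyl trifluoromethanesulfonate | COc1cc(C)c(C(=O)c2c(O)c(I)c(OS(=O)(=O)C(F)(F)F)cc2CCO[Si](C)(C)C(C)(C)C)c(OC)c1 | intermediate
13 | 5-(2-{[tert-butyl(dimethyl)silyl]oxy}ethyl)-4-(2,4-dimethoxy-6-methylbenzoyl)-2-iodo-3-methoxyphenyl trifluoromethanesulfonate | COc1cc(C)c(C(=O)c2c(CCO[Si](C)(C)C(C)(C)C)cc(OS(=O)(=O)C(F)(F)F)c(I)c2OC)c(OC)c1 | intermediate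
14 | 3-methoxyfuran | COc1ccoc1 | starting material
15 | arylmagnesium chloride from 13 (Mg–Cl in place of iodine), not isolated | COc1cc(C)c(C(=O)c2c(CCO[Si](C)(C)C(C)(C)C)cc(OS(=O)(=O)C(F)(F)F)c([Mg]Cl)c2OC)c(OC)c1 | intermediate
16 | 5-(2-{[tert-butyl(dimethyl)silyl]oxy}ethyl)-4-(2,4-dimethoxy-6-methylbenzoyl)-3-methoxybenzyne (triple bond between the former C–OTf and C–I carbons), not isolated | COc1cc(C)c(C(=O)C2=C(OC)C#CC=C2CCO[Si](C)(C)C(C)(C)C)c(OC)c1 | intermediate
17 | racemic (1R*,4R*)-[7-(2-{[tert-butyl(dimethyl)silyl]oxy}ethyl)-2,5-dimethoxy-1,4-dihydro-1,4-epoxynaphthalen-6-yl](2,4-dimethoxy-6-methylphenyl)methanone (one enantiomer drawn) | COC1=C[C@H]2O[C@@H]1c1cc(CCO[Si](C)(C)C(C)(C)C)c(C(=O)c3c(C)cc(OC)cc3OC)c(OC)c12 | intermediate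
18 | 7-(2-{[tert-butyl(dimethyl)silyl]oxy}ethyl)-6-(2,4-dimethoxy-6-methylbenzoyl)-2,5-dimethoxynaphthalen-1-ol, not isolated | COc1cc(C)c(C(=O)c2c(CCO[Si](C)(C)C(C)(C)C)cc3c(O)c(OC)ccc3c2OC)c(OC)c1 | intermediate
19 | 6-(2,4-dimethoxy-6-methylbenzoyl)-7-(2-hydroxyethyl)-2,5-dimethoxynaphthalen-1-ol | COc1cc(C)c(C(=O)c2c(CCO)cc3c(O)c(OC)ccc3c2OC)c(OC)c1 | intermediate
20 | [1-(benzyloxy)-7-(2-hydroxyethyl)-2,5-dimethoxynaphthalen-6-yl](2,4-dimethoxy-6-methylphenyl)methanone | COc1cc(C)c(C(=O)c2c(CCO)cc3c(OCc4ccccc4)c(OC)ccc3c2OC)c(OC)c1 | intermediate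
21 | 2-[1-(benzyloxy)-6-(2,4-dimethoxy-6-methylbenzoyl)-2,5-dimethoxynaphthalen-7-yl]acetaldehyde | COc1cc(C)c(C(=O)c2c(CC=O)cc3c(OCc4ccccc4)c(OC)ccc3c2OC)c(OC)c1 | intermediate
22 | racemic methyl 6-[1-(benzyloxy)-6-(2,4-dimethoxy-6-methylbenzoyl)-2,5-dimethoxynaphthalen-7-yl]-5-hydroxy-3-oxohexanoate | COC(=O)CC(=O)CC(O)Cc1cc2c(OCc3ccccc3)c(OC)ccc2c(OC)c1C(=O)c1c(C)cc(OC)cc1OC | intermediate
23 | methyl 6-[1-(benzyloxy)-6-(2,4-dimethoxy-6-methylbenzoyl)-2,5-dimethoxynaphthalen-7-yl]-3,5-dioxohexanoate | COC(=O)CC(=O)CC(=O)Cc1cc2c(OCc3ccccc3)c(OC)ccc2c(OC)c1C(=O)c1c(C)cc(OC)cc1OC | intermediate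
24 | 6-{[1-(benzyloxy)-6-(2,4-dimethoxy-6-methylbenzoyl)-2,5-dimethoxynaphthalen-7-yl]methyl}-4-hydroxy-2H-pyran-2-one | COc1cc(C)c(C(=O)c2c(Cc3cc(O)cc(=O)o3)cc3c(OCc4ccccc4)c(OC)ccc3c2OC)c(OC)c1 | intermediate
25 | 6-{[6-(2,4-dimethoxy-6-methylbenzoyl)-1-hydroxy-2,5-dimethoxynaphthalen-7-yl]methyl}-4-hydroxy-2H-pyran-2-one | COc1cc(C)c(C(=O)c2c(Cc3cc(O)cc(=O)o3)cc3c(O)c(OC)ccc3c2OC)c(OC)c1 | intermediate
26 | 6-(2,4-dimethoxy-6-methylbenzoyl)-7-[(4-hydroxy-2-oxo-2H-pyran-6-yl)methyl]-2,5-dimethoxynaphthalene-1,4-dione | COC1=CC(=O)c2c(OC)c(C(=O)c3c(C)cc(OC)cc3OC)c(Cc3cc(O)cc(=O)o3)cc2C1=O | intermediate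
27 | 6-(2,4-dihydroxy-6-methylbenzoyl)-2,5-dihydroxy-7-[(4-hydroxy-2-oxo-2H-pyran-6-yl)methyl]naphthalene-1,4-dione (CNP0158797.0) | Cc1cc(O)cc(O)c1C(=O)c1c(Cc2cc(O)cc(=O)o2)cc2c(c1O)C(=O)C=C(O)C2=O | target

## Step count and least certain steps

Total step count: 19. Longest linear sequence: 17 steps (steps 1 to 3 and 6 to 19, from but-3-yn-1-ol 1); steps 4 and 5 form the short branch to diene 8.

**Step 10 (key step).** The most likely failure is erosion of regioselectivity. One methoxy group polarizes the aryne only moderately, so bonding of furan C5 to C8a could compete and lead into the 3-methoxy series; addition of the Grignard reagent to the aryne is a second loss channel. The fallback adds a steric control element. It sets out from 13 and from 14: C2-lithiation of 14 and silylation would give 3-methoxy-2-(trimethylsilyl)furan F1. In the cycloaddition with aryne 16 the bulky silyl terminus avoids the aryne carbon flanked by the C5 methoxy group, which reinforces the electronic preference and should give the bridgehead-silylated cycloadduct F2. Under the acid and methanol of step 11 the C4–O bond ionizes as before and the silyl group leaves from C1 in place of the proton. The fallback rejoins the route at 19.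

**Step 7.** Iodination may take place at the other activated carbon, ortho to one hydroxyl and para to the other, or twice. That would place the later aryne on the wrong edge of ring B. The fallback dispenses with iodine and sets out from 10. Selective triflation of the free hydroxyl as in step 8 would give 5-(2-{[tert-butyl(dimethyl)silyl]oxy}ethyl)-4-(2,4-dimethoxy-6-methylbenzoyl)-3-hydroxyphenyl trifluoromethanesulfonate F3, and methylation as in step 9 its 3-methoxy analogue F4. Lithium 2,2,6,6-tetramethylpiperidide in THF at −78 °C, with 14 present, removes the proton between the methoxy and triflate groups, the most acidic ring hydrogen. Loss of triflate gives the same aryne 16, and the fallback rejoins the route at 17.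

**Step 11.** Protonation at the enol ether carbon followed by hydrolysis would cost the C2 methyl group, and desilylation may lag behind aromatization. The fallback opens the bridge under aprotic conditions and sets out from 17. tert-Butyldimethylsilyl triflate with 2,6-lutidine in CH2Cl2 at −78 °C silylates the bridging oxygen, the C4–O bond ionizes and the base removes the C1 proton. This gives the bis-silyl ether tert-butyl-protected at both oxygens, 1,7-bis-silylated naphthol F5. Tetrabutylammonium fluoride then removes both silyl groups, and the fallback rejoins the route at 19.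

**Step 16.** Under base the diketone enolate may undergo retro-Claisen cleavage or condense at carbon instead of lactonizing. The fallback closes ring D thermally and sets out from 21. Aldol addition of the lithium dienolate of 2,2,6-trimethyl-4H-1,3-dioxin-4-one would give the racemic hydroxy dioxinone F6, and periodinane oxidation the keto dioxinone F7. Heating in toluene at 110 °C releases acetone, and the acylketene is trapped by the ketone enol. The fallback rejoins the route at 24.

**Step 17.** Hydrogenation of the pyranone double bonds may accompany the hydrogenolysis. The fallback changes the order and sets out from 23. Hydrogenolysis before ring D exists would give the naphthol diketo ester F8, and lactonization with excess DBU under argon, as in step 16, rejoins the route at 25.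

## Further compounds

F1 | step 10 | 3-methoxy-2-(trimethylsilyl)furan | COc1ccoc1[Si](C)(C)C
F2 | step 10 | racemic [7-(2-{[tert-butyl(dimethyl)silyl]oxy}ethyl)-2,5-dimethoxy-1-(trimethylsilyl)-1,4-dihydro-1,4-epoxynaphthalen-6-yl](2,4-dimethoxy-6-methylphenyl)methanone (one enantiomer drawn) | COC1=C[C@H]2O[C@]1([Si](C)(C)C)c1cc(CCO[Si](C)(C)C(C)(C)C)c(C(=O)c3c(C)cc(OC)cc3OC)c(OC)c12
F3 | step 7 | 5-(2-{[tert-butyl(dimethyl)silyl]oxy}ethyl)-4-(2,4-dimethoxy-6-methylbenzoyl)-3-hydroxyphenyl trifluoromethanesulfonate | COc1cc(C)c(C(=O)c2c(O)cc(OS(=O)(=O)C(F)(F)F)cc2CCO[Si](C)(C)C(C)(C)C)c(OC)c1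
F4 | step 7 | 5-(2-{[tert-butyl(dimethyl)silyl]oxy}ethyl)-4-(2,4-dimethoxy-6-methylbenzoyl)-3-methoxyphenyl trifluoromethanesulfonate | COc1cc(C)c(C(=O)c2c(OC)cc(OS(=O)(=O)C(F)(F)F)cc2CCO[Si](C)(C)C(C)(C)C)c(OC)c1
F5 | step 11 | [1-{[tert-butyl(dimethyl)silyl]oxy}-7-(2-{[tert-butyl(dimethyl)silyl]oxy}ethyl)-2,5-dimethoxynaphthalen-6-yl](2,4-dimethoxy-6-methylphenyl)methanone | COc1cc(C)c(C(=O)c2c(CCO[Si](C)(C)C(C)(C)C)cc3c(O[Si](C)(C)C(C)(C)C)c(OC)ccc3c2OC)c(OC)c1
F6 | step 16 | racemic 6-{3-[1-(benzyloxy)-6-(2,4-dimethoxy-6-methylbenzoyl)-2,5-dimethoxynaphthalen-7-yl]-2-hydroxypropyl}-2,2-dimethyl-4H-1,3-dioxin-4-one | CC1(C)OC(CC(O)Cc2cc3c(OCc4ccccc4)c(OC)ccc3c(OC)c2C(=O)c2c(C)cc(OC)cc2OC)=CC(=O)O1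
F7 | step 16 | 6-{3-[1-(benzyloxy)-6-(2,4-dimethoxy-6-methylbenzoyl)-2,5-dimethoxynaphthalen-7-yl]-2-oxopropyl}-2,2-dimethyl-4H-1,3-dioxin-4-one | CC1(C)OC(CC(=O)Cc2cc3c(OCc4ccccc4)c(OC)ccc3c(OC)c2C(=O)c2c(C)cc(OC)cc2OC)=CC(=O)O1
F8 | step 17 | methyl 6-[6-(2,4-dimethoxy-6-methylbenzoyl)-1-hydroxy-2,5-dimethoxynaphthalen-7-yl]-3,5-dioxohexanoate | COC(=O)CC(=O)CC(=O)Cc1cc2c(O)c(OC)ccc2c(OC)c1C(=O)c1c(C)cc(OC)cc1OC
A1 | alternative 1 | 2-{2-[7-(2-benzyloxyethyl)-1,2,4,5-tetramethoxynaphthalen-6-yl]-2-oxoethyl}-6-methyl-4H-pyran-4-one | Cc1cc(=O)cc(CC(=O)c2c(CCOCc3ccccc3)cc3c(OC)c(OC)cc(OC)c3c2OC)o1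
A2 | alternative 1 | 1-[7-(2-benzyloxyethyl)-1,2,4,5-tetramethoxynaphthalen-6-yl]octane-1,3,5,7-tetrone | CC(=O)CC(=O)CC(=O)CC(=O)c1c(CCOCc2ccccc2)cc2c(OC)c(OC)cc(OC)c2c1OC
A3 | alternative 1 | [7-(2-benzyloxyethyl)-1,2,4,5-tetramethoxynaphthalen-6-yl](2,4-dihydroxy-6-methylphenyl)methanone | Cc1cc(O)cc(O)c1C(=O)c1c(CCOCc2ccccc2)cc2c(OC)c(OC)cc(OC)c2c1OC
A4 | alternative 2 | 1-(2,4-dimethoxy-6-methylphenyl)-3-{3,4,6-trimethoxy-2-[3-(4-methoxy-2-oxo-2H-pyran-6-yl)-2-oxopropyl]phenyl}propane-1,3-dione | COc1cc(C)c(C(=O)CC(=O)c2c(OC)cc(OC)c(OC)c2CC(=O)Cc2cc(OC)cc(=O)o2)c(OC)c1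
A5 | alternative 2 | (2,4-dimethoxy-6-methylphenyl){5-hydroxy-1,2,4-trimethoxy-7-[(4-methoxy-2-oxo-2H-pyran-6-yl)methyl]naphthalen-6-yl}methanone | COc1cc(C)c(C(=O)c2c(Cc3cc(OC)cc(=O)o3)cc3c(OC)c(OC)cc(OC)c3c2O)c(OC)c1
A6 | alternative 3 | 1-[7-(2-{[tert-butyl(dimethyl)silyl]oxy}ethyl)-1,2,4,5-tetramethoxynaphthalen-6-yl]but-2-yn-1-one | CC#CC(=O)c1c(CCO[Si](C)(C)C(C)(C)C)cc2c(OC)c(OC)cc(OC)c2c1OC
A7 | alternative 3 | [7-(2-{[tert-butyl(dimethyl)silyl]oxy}ethyl)-1,2,4,5-tetramethoxynaphthalen-6-yl](2,4-dihydroxy-6-methylphenyl)methanone | Cc1cc(O)cc(O)c1C(=O)c1c(CCO[Si](C)(C)C(C)(C)C)cc2c(OC)c(OC)cc(OC)c2c1OC
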